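The earlier runs and the new flask are calculated with constants of no real substance, noise included.

**The decision.** The vessel, closed, stirred and held at one temperature, is next to be charged as the teal run, with 0.420 M of Z and with J and Q as in amber. The question is whether so much Z buys more L.

| flask | Z | J | Q | time |
|---|---|---|---|---|
| green | 0.120 M | 0.132 M | 0.00120 M |  |
| blue | 0.0480 M | 0.0600 M | 0.00120 M |  |
| amber | 0.240 M | 0.132 M | 0.00120 M |  |
| red | 0.120 M | 0.132 M | 0.00240 M |  |
| teal | 0.420 M | 0.132 M | 0.00120 M | 6.9 min |

| green run: time / min | green run: [Z] / M | blue run: time / min | blue run: [Z] / M | amber run: time / min | amber run: [Z] / M | red run: time / min | red run: [Z] / M |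
|---|---|---|---|---|---|---|---|
| 0.86 | 0.1047 | 0.86 | 0.0372 | 0.86 | 0.2233 | 0.86 | 0.0925 |
| 1.7 | 0.0920 | 1.7 | 0.0281 | 1.7 | 0.2090 | 1.7 | 0.0676 |
| 2.6 | 0.0778 | 2.6 | 0.0194 | 2.6 | 0.1932 | 2.6 | 0.0429 |
| 3.5 | 0.0639 | 3.5 | 0.0124 | 3.5 | 0.1782 | 3.5 | 0.0246 |
| 4.3 | 0.0536 | 4.3 | 0.0079 | 4.3 | 0.1666 | 4.3 | 0.0119 |
| 5.2 | 0.0422 | 5.2 | 0.0042 | 5.2 | 0.1534 | 5.2 | 0.0038 |
| 6.0 | 0.0323 | 6.0 | 0.0020 | 6.0 | 0.1426 | 6.0 | 0.0018 |
| 6.9 | 0.0225 | 6.9 | 0.0011 | 6.9 | 0.1324 | 6.9 | 0 |

(scatter of a reading: 4 × 10⁻⁴ M)

- the exponent of [J] in the starting rate at the charge of the green run (at the point where two percent of the Z have become L)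
- the exponent of [Q] in the starting rate at the charge of the green run (at the point where two percent of the Z have become L)
- the blue run starts with 0.0720 M less of Z and of J than the green run, and with no L. Compared where both hold the same amount of Z, once fifteen percent of what the blue run was charged with has turned into L, is the blue run faster, slower or alike (within a tenth)?
- Z in the teal run at 6.9 min, as a share of the Z charged

- Overall: Z + J -> L, with Q as catalyst.
- Constant volume, constant temperature.
- Bound and free are read together.
- An order is taken over about fifteen percent of the charge, up and down.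

**What Z costs.** Up to 1.7 min, the green run loses Z at 0.0165 M min⁻¹ around a mean [Z] of 0.106 M. Over the same time the amber run, with the same charge of J and Q, loses Z at 0.0182 M min⁻¹ around 0.224 M. So a [Z] about twice as high gives a rate 1.10 times as great. If Q takes up Z in a fast, balanced step, then at fixed [J] and fixed charge of Q the reciprocal of the rate is a fixed part plus a part proportional to the reciprocal of [Z]. The slope read from these two runs is 1.18 min. This is the Z toll, the slope of reciprocal rate against reciprocal [Z] at this charge of J and Q. It is a reading and carries the scatter of 4 × 10⁻⁴ M.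

**Teal reckoned.** Each Z used takes one J, so the amber run is the pattern for how J falls in the teal run. Amber uses 0.108 M by 6.9 min. The higher mean [Z] of the teal run lowers the reciprocal rate by the toll times the fall in the reciprocal of [Z], and this multiplies that use by 1.05. My reckoning is therefore a use of 0.113 M, which leaves 73.1% of the teal charge of Z. J, the limiting reagent, is charged at less than Z, and 0.0189 M of it remains on this reckoning. The red run, with twice the Q of green, ran its first interval 1.87 times as fast as green, a greater factor than the gain from Z. The teal charge is kept as a test of the toll rather than as a way to more L.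

**The forecast.** It gives 0.25, 0.9, alike and 74.3%, in the order asked, and reads from the nearly flat rates that “the catalyst is close to saturated”; its last figure stands above mine.

**The flask.** The simulation gives 0.20, 0.91, alike and 72.8%, in the same order.

    Q + Z ⇌ QZ, settled at all times (106.0 M⁻¹)
    QZ + J ⇌ QZJ, settled at all times (59.10 M⁻¹)
    QZJ → L + Q (15.78 min⁻¹)
    Z + J → L (0.09660 M⁻¹ min⁻¹)
    Q + J ⇌ QJ, settled at all times (43.80 M⁻¹)

**What happened.** The teal run used 1.06 times amber's Z against the reckoned 1.05: at the start QZJ, the resting state at that moment, held about 87.1% of Q, and QZJ → L + Q ran beside Z + J → L, while by 6.9 min [J], bound forms counted, had fallen to about 0.0179 M and QZJ held about half of Q. The toll, carried at green's J to the blue run, puts L at a quarter of the blue charge of Z at 0.932 min, and the blue run, charged with 0.0600 M of J against green's 0.132 M, came there later, at 0.976 min.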